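The retrosynthesis cuts O1–C2 (ring C, dehydration), then C4a–C8a (ring A, Claisen), then C2–C3, C4–C4a and C5–C6 (carbanion acylations) and C7–C8 (ester self-condensation).
Enabling feature: ring A has oxygen on C5, C7 and C8a and the acyl carbon C4 on C4a, so it is an acylphloroglucinol. Its six carbons are the folded β-polycarbonyl chain C8a–C8–C7–C6–C5–C4a, in which C6 and C8 already carry OMe and C4a is the only CH2.
Forward, the chain grows from the acid end C8a towards ring B (C7–C8, C5–C6, C4–C4a, C2–C3). From the triketide stage on, the acid end is stored as a 4-hydroxy-2-pyrone (temporary ring O–C5–C6–C7–C8–C8a).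
Rings: ring B is bought, the pyrone is exchanged for ring A with Mg(OMe)2, and ring C closes last under acid through either of two equivalent ortho hydroxyls.
Stereochemistry: the target is achiral. Every CH(OMe) centre on the way lies between carbonyl groups, is labile and ends as an sp2 carbon, so nothing needs to be controlled.

Key step: step 6

Remark on the chemistry: atom labels follow the flavone numbering of 12; compounds 2, 4, 9, 10 and 11 are drawn as keto tautomers and handled as racemates or epimer mixtures because their CH(OMe) centres are configurationally labile; LiN(iPr)2 and Mg(OMe)2 are used as purchased solutions.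

Step 1
Reactants: 1 methyl methoxyacetate (two molecules)
Product: 2 methyl 2,4-dimethoxy-3-oxobutanoate
Conditions: NaH (0.55 equiv), THF, 0 to 50 °C; then cold 1 M HCl
Reagents that add atoms: none
Why: Claisen self-condensation, in which the enolate of one molecule of 1 acylates a second one (C7–C8 bond), deprotonation of the β-keto ester drives the equilibrium, and no cross-product can arise because both partners are the same ester.

Step 2
Reactants: 2 methyl 2,4-dimethoxy-3-oxobutanoate; 3 N-methoxy-N-methylacetamide
Product: 4 methyl 2,4-dimethoxy-3,5-dioxohexanoate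
Conditions: LiN(iPr)2 (2.3 equiv), THF, −78 to 0 °C; 3 (1.1 equiv), −78 to 0 °C; then 1 M HCl
Reagents that add atoms: none
Why: γ-Acylation of a β-keto ester dianion with a Weinreb amide, in which twofold deprotonation of 2 places the last-formed and most nucleophilic carbanion on C6 (the only C–H acid left), and the lithium-chelated tetrahedral adduct survives until the quench, so the acidic product cannot protonate unreacted dianion (C5–C6 bond).

Step 3
Reactants: 4 methyl 2,4-dimethoxy-3,5-dioxohexanoate
Product: 5 4-hydroxy-3,5-dimethoxy-6-methyl-2H-pyran-2-one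
Conditions: DBU (1.2 equiv), toluene, 80 °C; then 1 M HCl
Reagents that add atoms: none
Why: Base-mediated lactonization of a 3,5-dioxo ester, in which the enolate oxygen on C5 attacks the ester carbonyl C8a (6-exo-trig), methoxide leaves, and enolization of the C7 ketone gives the 4-hydroxy-2-pyrone as its stable DBU salt, while the terminal methyl group is far too weakly acidic under these conditions to compete as a carbon nucleophile.

Step 4
Reactants: 5 4-hydroxy-3,5-dimethoxy-6-methyl-2H-pyran-2-one; 6 N,2-dimethoxy-N-methylacetamide
Product: 7 4-hydroxy-3,5-dimethoxy-6-(3-methoxy-2-oxopropyl)-2H-pyran-2-one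
Conditions: LiN(iPr)2 (2.3 equiv), THF, −78 to −20 °C; 6 (1.1 equiv), −78 to 0 °C; then 1 M HCl
Reagents that add atoms: none
Why: Lateral (vinylogous) acylation of a 4-hydroxy-6-methyl-2-pyrone dianion, in which the methyl group (C4a) is the only C–H acid after the hydroxyl because both ring positions of the pyrone carry methoxy groups, and the Weinreb amide stops cleanly at the ketone and cannot self-condense as the corresponding ester would (C4–C4a bond).

Step 5
Reactants: 7 4-hydroxy-3,5-dimethoxy-6-(3-methoxy-2-oxopropyl)-2H-pyran-2-one; 8 methyl 2,4,5-trimethoxybenzoate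
Product: 9 4-hydroxy-3,5-dimethoxy-6-[3-methoxy-2,4-dioxo-4-(2,4,5-trimethoxyphenyl)butyl]-2H-pyran-2-one
Conditions: LiN(iPr)2 (4.2 equiv), THF, −78 to 0 °C; 8 (1.0 equiv), 0 to 23 °C; then cold 1 M HCl
Reagents that add atoms: none
Why: Terminal Claisen-type aroylation of a β-polycarbonyl polyanion, in which threefold deprotonation of 7 (hydroxyl, C4a–H, then C3–H as the only remaining C–H acid) leaves the most basic and most reactive carbanion on C3, this carbanion attacks the non-enolizable ester 8 (C2–C3 bond), and the fourth equivalent of base takes up the acidic proton of the new 1,3-diketone.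

Step 6
Reactants: 9 4-hydroxy-3,5-dimethoxy-6-[3-methoxy-2,4-dioxo-4-(2,4,5-trimethoxyphenyl)butyl]-2H-pyran-2-one
Product: 11 2-methoxy-1-(2,4,6-trihydroxy-3,5-dimethoxyphenyl)-3-(2,4,5-trimethoxyphenyl)propane-1,3-dione, via open-chain tetraketo ester 10 (not isolated)
Conditions: Mg(OMe)2 (6 equiv), MeOH, reflux, argon; then cold 1 M HCl
Reagents that add atoms: Mg(OMe)2, magnesium dimethoxide, C[O-].C[O-].[Mg+2] (one methoxy group is built into 10 and is expelled again on closure to 11; none of it stays in 11)
Why: Mg(OMe)2 first opens the lactone at C8a to the magnesium-chelated open-chain ester 10, because a carbanion on C4a cannot reach the carbonyl of the intact pyrone (that bond would create an oxetane inside a bicyclo[3.1.1] frame with bridgehead alkenes). In 10 the C4a carbanion, doubly activated by the C4 and C5 carbonyls, adds to the ester carbonyl C8a, methoxide leaves, and the cyclohexanetrione enolizes to the aromatic acylphloroglucinol 11, whose formation as a magnesium phenoxide makes the sequence irreversible. The closest known reaction type is the Mg(OMe)2-induced ring transformation of 6-(2-oxoalkyl)-4-hydroxy-2-pyrones into acylphloroglucinols, an intramolecular Claisen (Dieckmann-type) condensation. Ring A (C4a–C5–C6–C7–C8–C8a) closes in the 6-exo-trig mode with the C8a carbonyl oxygen outside the new ring; no stereocentre is formed and the labile one at C3 is simply carried along. The step needs Claisen rather than aldol folding and C4a rather than C3, C6 or C8 as the nucleophile: each six-membered aldol closure open to the chain (C8 to C4, C6 to C2, C3 to C7) would turn a methoxy-bearing carbon into a quaternary centre that cannot aromatize, so these additions revert, whereas C4a is the only CH2 and its closure ends in an arene. Chelation by the magnesium ion keeps the β-dicarbonyl units enolized, which shields the C2/C4 diketone from retro-Claisen cleavage by methoxide and holds C4a close to C8a.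

Step 7
Reactants: 11 2-methoxy-1-(2,4,6-trihydroxy-3,5-dimethoxyphenyl)-3-(2,4,5-trimethoxyphenyl)propane-1,3-dione
Product: 12 5,7-dihydroxy-3,6,8,2',4',5'-hexamethoxyflavone
Conditions: H2SO4 (cat.), AcOH, 90 °C
Reagents that add atoms: none
Why: Acid-catalysed cyclodehydration of an o-hydroxyaryl 1,3-diketone (the closing step of a Baker–Venkataraman flavone synthesis), in which a hydroxyl ortho to C4a adds to the protonated C2 carbonyl (6-exo-trig) and the hemiketal loses water, the two ortho hydroxyls being equivalent by the symmetry of ring A so that only one flavone can form, the other hydroxyl becoming the chelated 5-OH, and the aryl methyl ethers tolerating catalytic acid.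

Compound list
1 | methyl methoxyacetate | COCC(=O)OC | starting material
2 | methyl 2,4-dimethoxy-3-oxobutanoate (racemic, labile centre) | COCC(=O)C(OC)C(=O)OC | intermediate
3 | N-methoxy-N-methylacetamide | CC(=O)N(C)OC | starting material
4 | methyl 2,4-dimethoxy-3,5-dioxohexanoate (epimer mixture, labile centres) | CC(=O)C(OC)C(=O)C(OC)C(=O)OC | intermediate
5 | 4-hydroxy-3,5-dimethoxy-6-methyl-2H-pyran-2-one | CC1=C(OC)C(O)=C(OC)C(=O)O1 | intermediate
6 | N,2-dimethoxy-N-methylacetamide | COCC(=O)N(C)OC | starting material
7 | 4-hydroxy-3,5-dimethoxy-6-(3-methoxy-2-oxopropyl)-2H-pyran-2-one | COCC(=O)CC1=C(OC)C(O)=C(OC)C(=O)O1 | intermediate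
8 | methyl 2,4,5-trimethoxybenzoate | COC(=O)c1cc(OC)c(OC)cc1OC | starting material
9 | 4-hydroxy-3,5-dimethoxy-6-[3-methoxy-2,4-dioxo-4-(2,4,5-trimethoxyphenyl)butyl]-2H-pyran-2-one (racemic, labile centre) | O=C1OC(CC(=O)C(OC)C(=O)c2cc(OC)c(OC)cc2OC)=C(OC)C(O)=C1OC | intermediate
10 | methyl 2,4,8-trimethoxy-3,5,7,9-tetraoxo-9-(2,4,5-trimethoxyphenyl)nonanoate (open-chain tetraketo ester, epimer mixture, not isolated) | COC(=O)C(OC)C(=O)C(OC)C(=O)CC(=O)C(OC)C(=O)c1cc(OC)c(OC)cc1OC | intermediate
11 | 2-methoxy-1-(2,4,6-trihydroxy-3,5-dimethoxyphenyl)-3-(2,4,5-trimethoxyphenyl)propane-1,3-dione (racemic, labile centre) | COC(C(=O)c1cc(OC)c(OC)cc1OC)C(=O)c1c(O)c(OC)c(O)c(OC)c1O | intermediate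
12 | 5,7-dihydroxy-3,6,8,2',4',5'-hexamethoxyflavone (achiral) | COc1cc(OC)c(-c2oc3c(OC)c(O)c(OC)c(O)c3c(=O)c2OC)cc1OC | target

Total step count: 7. Longest linear sequence: 7 steps (1 to 12).

Steps most likely to fail

Step 5. Acyl transfer from the electron-rich, ortho-substituted benzoate may be slow. Proton exchange with the product and decay of the polyanion on warming could then overtake C2–C3 bond formation. The fallback forms this bond at the alcohol oxidation level and sets out from 7. Triply deprotonated 7 (LiN(iPr)2, THF, −78 °C) is treated with commercial 2,4,5-trimethoxybenzaldehyde. This is a much better electrophile, and its aldolate is no proton source. The addition should give 4-hydroxy-6-[4-hydroxy-3-methoxy-2-oxo-4-(2,4,5-trimethoxyphenyl)butyl]-3,5-dimethoxy-2H-pyran-2-one F1 as a diastereomer mixture. Oxidation of the benzylic alcohol with Dess–Martin periodinane in CH2Cl2 removes both new centres and returns to the route at 9.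

Step 6. Methoxide may cleave the non-enolized fraction of the 2-methoxy-1,3-diketone terminus (retro-Claisen loss of the aroyl group) faster than ring A closes. The reaction may also stall after ring opening. The fallback makes the same C4a–C8a bond on the smaller pyrone, which has no cleavable diketone, and attaches ring B afterwards. It sets out from 7. Mg(OMe)2 in MeOH at reflux should lead through methyl 2,4,8-trimethoxy-3,5,7-trioxooctanoate F2 to 2-methoxy-1-(2,4,6-trihydroxy-3,5-dimethoxyphenyl)ethan-1-one F3. Exhaustive deprotonation of F3 with LiN(SiMe3)2 (5 equiv, THF, −78 to −10 °C) and C-aroylation of the enolate carbon with one equivalent of 2,4,5-trimethoxybenzoyl chloride follow. This is the known protecting-group-free conversion of polyhydroxyacetophenones into o-hydroxyaryl 1,3-diketones, and it comes back to the route at 11. The detour also bypasses step 5.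

Step 2. The hindered, strongly basic secondary carbanion at C6 may deprotonate the acetamide, or strip its N-methoxy group, instead of adding to the carbonyl. The fallback replaces the dianion by its neutral silyl equivalent and sets out from 2. Me3SiCl and Et3N give methyl 2,4-dimethoxy-3-(trimethylsilyloxy)but-2-enoate F4. LiN(iPr)2 followed by Me3SiCl (THF, −78 °C) then gives 1,2,4-trimethoxy-1,3-bis(trimethylsilyloxy)buta-1,3-diene F5. Both are mixtures of geometric isomers, and the geometry has no consequence. Mukaiyama-type acylation of the terminal diene carbon with acetyl chloride (CH2Cl2, −78 to 20 °C) and aqueous work-up come back to the route at 4.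

Further compounds
F1 | step 5 | 4-hydroxy-6-[4-hydroxy-3-methoxy-2-oxo-4-(2,4,5-trimethoxyphenyl)butyl]-3,5-dimethoxy-2H-pyran-2-one (diastereomer mixture, racemic) | O=C1OC(CC(=O)C(OC)C(O)c2cc(OC)c(OC)cc2OC)=C(OC)C(O)=C1OC
F2 | step 6 | methyl 2,4,8-trimethoxy-3,5,7-trioxooctanoate (epimer mixture, not isolated) | COCC(=O)CC(=O)C(OC)C(=O)C(OC)C(=O)OC
F3 | step 6 | 2-methoxy-1-(2,4,6-trihydroxy-3,5-dimethoxyphenyl)ethan-1-one | COCC(=O)c1c(O)c(OC)c(O)c(OC)c1O
F4 | step 2 | methyl 2,4-dimethoxy-3-(trimethylsilyloxy)but-2-enoate (E/Z mixture) | COCC(O[Si](C)(C)C)=C(OC)C(=O)OC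
F5 | step 2 | 1,2,4-trimethoxy-1,3-bis(trimethylsilyloxy)buta-1,3-diene (mixture of geometric isomers) | COC=C(O[Si](C)(C)C)C(OC)=C(OC)O[Si](C)(C)C
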